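Of the Q charged in alder, 25 % stood unspent at 15.0 h and 34 % stood as D, so the remainder had gone elsewhere.

| flask | Q | E | remark | time |
|---|---|---|---|---|
| alder | 20 mM | 19 mM | run made earlier |  |
| ash | 10 mM | 19 mM | run made earlier |  |
| oak | 15 mM | 19 mM | run made earlier |  |
| green | 20 mM | 19.0 mM | everything together at the start | 15 h |
| grey | 20 mM (fed, over 6.0 h) | 19.0 mM | all else is in the flask from the start; the feed brings no volume worth counting | 15 h |
| ochre | 20 mM | 19.0 mM (fed, over 6.0 h) | all else is in the flask from the start; the feed brings no volume worth counting | 15 h |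

| run | time / h | D / % | Q / % |
|---|---|---|---|
| alder | 1.33 | 8 | 84 |
| alder | 2.00 | 13 | 79 |
| alder | 3.00 | 16 | 69 |
| alder | 5.00 | 19 | 55 |
| alder | 10.0 | 29 | 39 |
| alder | 15.0 | 34 | 25 |
| ash | 2.00 | 12 | 78 |
| ash | 4.00 | 23 | 61 |
| ash | 6.00 | 29 | 53 |
| ash | 8.00 | 32 | 41 |
| ash | 10.0 | 33 | 39 |
| ash | 12.0 | 41 | 35 |
| oak | 1.00 | 6 | 87 |
| oak | 1.50 | 12 | 81 |
| oak | 2.50 | 16 | 73 |
| oak | 4.00 | 21 | 62 |
| oak | 8.00 | 30 | 41 |
| oak | 12.0 | 34 | 32 |

(scatter of a reading: 2 percentage points)

1. the flask with the highest amount of D, in percent of the Q charged ("all alike" if they lie within 1.5 percentage points) (green / grey / ochre / all alike)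
2. final D, as a percentage of the Q charged, in green
3. final D, as a percentage of the Q charged, in grey
4. final D, as a percentage of the Q charged, in ochre



From that last alder reading I took 1.21 as the toll, the Q lost by other paths per Q turned into D, an inverted selectivity factor. Green repeated alder, so I expected 34 % there, and grey had its whole charge of E from the start, so I expected no raised toll there. During the feed in ochre, the E delivered so far averaged 9.50 mM, before any use, against 19 mM charged in alder. E was never varied, so I assumed the toll went inversely with E, which made it about 2.41 in ochre during the feed, and both of my bounds rest on that assumption.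

For my bound from above I gave ochre alder's spending, with the doubled toll on the Q alder had spent by 5.00 h and the plain toll on the rest: 26.8 %. For my bound from below I used the doubled toll throughout, on Q spent only as far as alder's 10.0 h reading: 17.9 %.

The forecast gave green 35 %, grey 31 % and ochre 31 %, with green highest, arguing that "Ochre starves Q of E early", so its ochre stood above my bracket.

The flasks gave green 34.9 %, grey 32.9 % and ochre 25.9 %, so ochre fell inside the bracket and green was highest.

    Q + E → D (k = 3.76 L mol⁻¹ h⁻¹)
    Q + E → J, rate k2*[Q] as long as [E] is above zero (k = 0.0360 h⁻¹)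
    2 Q → Z (k = 0.655 L mol⁻¹ h⁻¹)

At 6.00 h, the toll stood at 2.44 in ochre against 0.795 in grey. At 15.0 h it stood at 1.76 in ochre against 1.03 in grey.

A further flask, green with its Q lowered to 8.0 mM, kept 22.7 % of its Q unspent at 15.0 h. The toll read from ash's last reading, 0.585, gives about 48.7 % of D in that flask, and the computed flask gave 45.4 %.

The numbers in the tables were generated by integration for an exercise; noise was put on by code.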